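**Retrosynthetic overview**
- Target ⇐ removal of two MOM ethers ⇐ isopropenyl carbinol ⇐ methylenation of a methyl ketone ⇐ MeLi opening of a malate-derived dioxolanone on C8.
- Key disconnection C8–CH2: light-driven decarboxylative C–H alkylation of 6-prenylgenistein 7,4'-bis(MOM) ether with the redox-active ester of L-malic acid acetonide. The (S) centre is bought and never reacts.
- C6-prenyl ⇐ Suzuki–Miyaura prenylation of the C6 iodide ⇐ iodination ortho to the free 5-OH of genistein 7,4'-bis(MOM) ether ⇐ genistein.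
- No ring is built: rings A, B and C come with genistein. Order: protect, substitute C6, substitute C8, finish the side chain, deprotect.

Assumption: genistein, prenylboronic acid pinacol ester and (S)-2,2-dimethyl-5-oxo-1,3-dioxolane-4-acetic acid (the acetonide of natural L-malic acid) are bought.

**Route**

Step 1
Reactants: 1 genistein
Product: 2 genistein 7,4'-bis(methoxymethyl) ether
Conditions: MOMCl (2.3 equiv), K2CO3 (2.5 equiv), acetone, 0 °C to rt
Reagents that add atoms: chloromethyl methyl ether, COCCl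
Why: Williamson-type O-alkylation (MOM protection) in which K2CO3 ionises only the acidic 7- and 4'-OH groups, while the 5-OH is hydrogen-bonded to the C4 carbonyl and stays free; no stereocentre is involved.

Step 2
Reactants: 2 genistein 7,4'-bis(methoxymethyl) ether
Product: 3 C6-iodogenistein 7,4'-bis(methoxymethyl) ether
Conditions: NIS (1.05 equiv), DMF, 0 °C to rt, dark
Reagents that add atoms: N-iodosuccinimide, O=C1CCC(=O)N1I
Why: Electrophilic aromatic iodination, which under neutral NIS goes ortho to the free 5-OH (C6) in 5-hydroxy-7-alkoxy(iso)flavones (recalled precedent, not checked here), whereas C8 attack needs a 5-O-protected ring; ring B is far less activated.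

Step 3
Reactants: 3 C6-iodogenistein 7,4'-bis(methoxymethyl) ether; 4 prenylboronic acid pinacol ester
Product: 5 wighteone (6-prenylgenistein) 7,4'-bis(methoxymethyl) ether
Conditions: 4 (1.5 equiv), PdCl2(dppf) (5 mol %), K3PO4 (3 equiv), THF–H2O 10:1, 65 °C
Reagents that add atoms: none
Why: Suzuki–Miyaura allylation in which the bidentate dppf ligand lets the allyl–palladium intermediate equilibrate, so reductive elimination occurs at the unhindered CH2 terminus and gives the linear prenyl group; the MOM ethers survive aqueous phosphate.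

Step 4
Reactants: 5 wighteone 7,4'-bis(methoxymethyl) ether; 6 (S)-2,2-dimethyl-5-oxo-1,3-dioxolane-4-acetic acid
Product: 9 C8-{[(4S)-2,2-dimethyl-5-oxo-1,3-dioxolan-4-yl]methyl}wighteone 7,4'-bis(methoxymethyl) ether, via redox-active ester 7 (not isolated), via cyclohexadienone tautomer 8 (not isolated)
Conditions: 6 (2 equiv), N-hydroxyphthalimide (2 equiv), DIC (2 equiv), MeCN, rt, 2 h; then 5 (1 equiv), [Ir(dF(CF3)ppy)2(dtbbpy)]PF6 (1 mol %), K2HPO4 (2 equiv), degassed, 450 nm LEDs, 25 °C
Reagents that add atoms: none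
Why: Proposed new method: redox-neutral photoredox para-C–H alkylation of a free phenol by decarboxylative radical–radical cross-coupling, in which the excited iridium photocatalyst oxidises the hydrogen-bonded 5-phenol of 5 (phosphate-assisted proton-coupled electron transfer) to a phenoxyl radical that is long-lived because both ortho carbons (C4a, C6) are substituted and its own C8–C8' dimer would be a crowded tetra-ortho-substituted biaryl, the reduced photocatalyst then passes an electron to 7, which loses phthalimide anion and CO2 to give the primary alkyl radical, and this short-lived radical is captured by the persistent phenoxyl radical at C8, the only unsubstituted ring-A carbon and the para site of high spin density, to give dienone 8, which tautomerises to 9; the phthalimide anion takes up the phenol proton so no external oxidant or reductant is needed, and the stereocentre sits β to the radical in a ring that is never opened, so it is carried through unchanged; the closest known reaction types are photoredox radical–radical couplings governed by the persistent-radical effect, decarboxylative couplings of N-acyloxyphthalimides, C-alkylation of phenolates through photoactive electron donor–acceptor complexes, and trapping of alkyl radicals by hindered phenoxyl radicals at the para carbon.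

Step 5
Reactants: 9 C8-{[(4S)-2,2-dimethyl-5-oxo-1,3-dioxolan-4-yl]methyl}wighteone 7,4'-bis(methoxymethyl) ether
Product: 11 C8-[(2S)-2-hydroxy-3-oxobutyl]wighteone 7,4'-bis(methoxymethyl) ether, via lithium hemiketal adduct 10 (not isolated)
Conditions: MeLi (2.3 equiv), THF, −78 °C; AcOH quench at −78 °C, then rt
Reagents that add atoms: methyllithium, [Li]C
Why: Organolithium mono-addition to a 1,3-dioxolan-4-one (α-hydroxy ketone synthesis), in which the first equivalent of MeLi turns the 5-OH into a lithium chelate that deactivates the chromone as an electrophile and the second adds to the activated lactone to give a tetrahedral adduct that is stable at −78 °C and collapses to ketone and acetone only on quench, so there is no double addition; the stereocentre is not a reacting centre and is retained.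

Step 6
Reactants: 11 C8-[(2S)-2-hydroxy-3-oxobutyl]wighteone 7,4'-bis(methoxymethyl) ether
Product: 12 C8-[(2S)-2-hydroxy-3-methylbut-3-en-1-yl]wighteone 7,4'-bis(methoxymethyl) ether
Conditions: Zn, CH2Br2, TiCl4 (pre-formed Lombardo reagent, 6 equiv), THF–CH2Cl2, 0 °C to rt
Reagents that add atoms: dibromomethane, BrCBr
Why: Takai–Lombardo methylenation, whose non-basic zinc/titanium methylene reagent converts the ketone without enolising the neighbouring carbinol stereocentre, leaves the vinylogous-ester chromone carbonyl alone and tolerates the free OH groups when used in excess.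

Step 7
Reactants: 12 C8-[(2S)-2-hydroxy-3-methylbut-3-en-1-yl]wighteone 7,4'-bis(methoxymethyl) ether
Product: 13 CNP0203531.1 (5,7-dihydroxy-8-[(2S)-2-hydroxy-3-methylbut-3-en-1-yl]-3-(4-hydroxyphenyl)-6-(3-methylbut-2-en-1-yl)-4H-chromen-4-one)
Conditions: HCl (0.5 M) in MeOH–THF, 30 °C
Reagents that add atoms: none
Why: Acid-catalysed transacetalisation of the two aryl MOM ethers to methanol, where dilute acid near room temperature spares the prenyl group and the allylic alcohol with its stereocentre.

**Compound list**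
1 | genistein (5,7-dihydroxy-3-(4-hydroxyphenyl)-4H-chromen-4-one) | Oc1ccc(cc1)-c1coc2cc(O)cc(O)c2c1=O | starting material
2 | 5-hydroxy-7-(methoxymethoxy)-3-[4-(methoxymethoxy)phenyl]-4H-chromen-4-one | COCOc1ccc(cc1)-c1coc2cc(OCOC)cc(O)c2c1=O | intermediate
3 | 5-hydroxy-6-iodo-7-(methoxymethoxy)-3-[4-(methoxymethoxy)phenyl]-4H-chromen-4-one | COCOc1ccc(cc1)-c1coc2cc(OCOC)c(I)c(O)c2c1=O | intermediate
4 | 4,4,5,5-tetramethyl-2-(3-methylbut-2-en-1-yl)-1,3,2-dioxaborolane (prenylboronic acid pinacol ester) | CC(C)=CCB1OC(C)(C)C(C)(C)O1 | starting material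
5 | 5-hydroxy-7-(methoxymethoxy)-3-[4-(methoxymethoxy)phenyl]-6-(3-methylbut-2-en-1-yl)-4H-chromen-4-one | COCOc1ccc(cc1)-c1coc2cc(OCOC)c(CC=C(C)C)c(O)c2c1=O | intermediate
6 | 2-[(4S)-2,2-dimethyl-5-oxo-1,3-dioxolan-4-yl]acetic acid (acetonide of L-malic acid) | CC1(C)O[C@@H](CC(=O)O)C(=O)O1 | starting material
7 | 1,3-dioxoisoindolin-2-yl 2-[(4S)-2,2-dimethyl-5-oxo-1,3-dioxolan-4-yl]acetate | CC1(C)O[C@@H](CC(=O)ON2C(=O)c3ccccc3C2=O)C(=O)O1 | intermediate
8 | 8-{[(4S)-2,2-dimethyl-5-oxo-1,3-dioxolan-4-yl]methyl}-7-(methoxymethoxy)-3-[4-(methoxymethoxy)phenyl]-6-(3-methylbut-2-en-1-yl)-8H-chromene-4,5-dione (C8 epimers, keto tautomer of 9) | CC1(C)O[C@@H](CC2C(OCOC)=C(CC=C(C)C)C(=O)C3=C2OC=C(c2ccc(OCOC)cc2)C3=O)C(=O)O1 | intermediate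
9 | 8-{[(4S)-2,2-dimethyl-5-oxo-1,3-dioxolan-4-yl]methyl}-5-hydroxy-7-(methoxymethoxy)-3-[4-(methoxymethoxy)phenyl]-6-(3-methylbut-2-en-1-yl)-4H-chromen-4-one | CC1(C)O[C@@H](Cc2c(OCOC)c(CC=C(C)C)c(O)c3c(=O)c(-c4ccc(OCOC)cc4)coc23)C(=O)O1 | intermediate
10 | dilithium salt (5-phenoxide and hemiketal alkoxide) of 5-hydroxy-8-{[(4S)-5-hydroxy-2,2,5-trimethyl-1,3-dioxolan-4-yl]methyl}-7-(methoxymethoxy)-3-[4-(methoxymethoxy)phenyl]-6-(3-methylbut-2-en-1-yl)-4H-chromen-4-one | [Li+].[Li+].CC1(C)O[C@@H](Cc2c(OCOC)c(CC=C(C)C)c([O-])c3c(=O)c(-c4ccc(OCOC)cc4)coc23)C(C)([O-])O1 | intermediate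
11 | 5-hydroxy-8-[(2S)-2-hydroxy-3-oxobutyl]-7-(methoxymethoxy)-3-[4-(methoxymethoxy)phenyl]-6-(3-methylbut-2-en-1-yl)-4H-chromen-4-one | CC(=O)[C@@H](O)Cc1c(OCOC)c(CC=C(C)C)c(O)c2c(=O)c(-c3ccc(OCOC)cc3)coc12 | intermediate
12 | 5-hydroxy-8-[(2S)-2-hydroxy-3-methylbut-3-en-1-yl]-7-(methoxymethoxy)-3-[4-(methoxymethoxy)phenyl]-6-(3-methylbut-2-en-1-yl)-4H-chromen-4-one | C=C(C)[C@@H](O)Cc1c(OCOC)c(CC=C(C)C)c(O)c2c(=O)c(-c3ccc(OCOC)cc3)coc12 | intermediate
13 | 5,7-dihydroxy-8-[(2S)-2-hydroxy-3-methylbut-3-en-1-yl]-3-(4-hydroxyphenyl)-6-(3-methylbut-2-en-1-yl)-4H-chromen-4-one (CNP0203531.1) | C=C(C)[C@@H](O)Cc1c(O)c(CC=C(C)C)c(O)c2c(=O)c(-c3ccc(O)cc3)coc12 | target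

**Totals and risks**

Total step count: 7. Longest linear sequence: 7 (1 to 13; 4 and 6 are bought).

The three steps most likely to fail:

The step-4 photochemical C–H alkylation (the proposed new reaction) may lose to dimerisation of the phenoxyl radical, to simple reduction of the alkyl radical, or to a second alkylation at C8. The fallback uses known chemistry, sets out from 3 and comes back at 9. NBS (DMF, 0 °C) brominates the last free ring-A position of 3 and gives 8-bromo-5-hydroxy-6-iodo-7-(methoxymethoxy)-3-[4-(methoxymethoxy)phenyl]-4H-chromen-4-one F1. Suzuki–Miyaura coupling of F1 with 4 at the C–I bond only (PdCl2(dppf), K3PO4, THF–H2O, 45 °C) gives 8-bromo-5-hydroxy-7-(methoxymethoxy)-3-[4-(methoxymethoxy)phenyl]-6-(3-methylbut-2-en-1-yl)-4H-chromen-4-one F2. The aryl bromide F2 and the redox-active ester 7 (made as in step 4) are then joined by the established nickel-catalysed photochemical decarboxylative arylation (NiBr2(dme), 4,4'-di-tert-butyl-2,2'-bipyridine, Hantzsch ester, NaHCO3, DMA, 405 nm LEDs, rt), which gives 9.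

The step-3 Suzuki prenylation may give protodeiodination or some branched (1,1-dimethylallyl) isomer at the hindered C6 position. The fallback replaces cross-coupling by a sigmatropic route, sets out from 2 and comes back at 5. Copper-catalysed O-alkylation of the 5-OH of 2 with 3-chloro-3-methylbut-1-yne (CuCl2, DBU, MeCN, 0 °C) gives 7-(methoxymethoxy)-3-[4-(methoxymethoxy)phenyl]-5-[(2-methylbut-3-yn-2-yl)oxy]-4H-chromen-4-one F3. Semi-hydrogenation (H2, Pd/CaCO3 poisoned with Pb(OAc)2, quinoline, EtOAc) gives 7-(methoxymethoxy)-3-[4-(methoxymethoxy)phenyl]-5-[(2-methylbut-3-en-2-yl)oxy]-4H-chromen-4-one F4. Aromatic Claisen rearrangement of F4 (N,N-diethylaniline, 130 °C) can only reach C6, the single free ortho carbon, and delivers the linear prenyl group of 5.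

The step-6 methylenation may stall on the hydroxylated, chelating substrate, or the Lewis-acidic titanium may attack the MOM ethers. The fallback is a Peterson olefination, sets out from 11 and comes back at 12. Addition of Me3SiCH2MgCl in the presence of CeCl3 (THF, −78 to 0 °C), a weakly basic reagent that does not enolise the ketone, gives 5-hydroxy-8-[(2S)-2,3-dihydroxy-3-methyl-4-(trimethylsilyl)butyl]-7-(methoxymethoxy)-3-[4-(methoxymethoxy)phenyl]-6-(3-methylbut-2-en-1-yl)-4H-chromen-4-one F5 as a mixture of epimers at the new carbinol. Elimination with KH (THF, rt) then gives the 1,1-disubstituted alkene 12.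

**Further compounds**
F1 | step 4 | 8-bromo-5-hydroxy-6-iodo-7-(methoxymethoxy)-3-[4-(methoxymethoxy)phenyl]-4H-chromen-4-one | COCOc1ccc(cc1)-c1coc2c(Br)c(OCOC)c(I)c(O)c2c1=O
F2 | step 4 | 8-bromo-5-hydroxy-7-(methoxymethoxy)-3-[4-(methoxymethoxy)phenyl]-6-(3-methylbut-2-en-1-yl)-4H-chromen-4-one | COCOc1ccc(cc1)-c1coc2c(Br)c(OCOC)c(CC=C(C)C)c(O)c2c1=O
F3 | step 3 | 7-(methoxymethoxy)-3-[4-(methoxymethoxy)phenyl]-5-[(2-methylbut-3-yn-2-yl)oxy]-4H-chromen-4-one | COCOc1ccc(cc1)-c1coc2cc(OCOC)cc(OC(C)(C)C#C)c2c1=O
F4 | step 3 | 7-(methoxymethoxy)-3-[4-(methoxymethoxy)phenyl]-5-[(2-methylbut-3-en-2-yl)oxy]-4H-chromen-4-one | COCOc1ccc(cc1)-c1coc2cc(OCOC)cc(OC(C)(C)C=C)c2c1=O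
F5 | step 6 | 5-hydroxy-8-[(2S)-2,3-dihydroxy-3-methyl-4-(trimethylsilyl)butyl]-7-(methoxymethoxy)-3-[4-(methoxymethoxy)phenyl]-6-(3-methylbut-2-en-1-yl)-4H-chromen-4-one (C3 epimers) | C[Si](C)(C)CC(C)(O)[C@@H](O)Cc1c(OCOC)c(CC=C(C)C)c(O)c2c(=O)c(-c3ccc(OCOC)cc3)coc12
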